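The numbers of this flask are made up, and the outcome is calculated.

You charge 2.6 M of substrate to both flasks, and they differ in the partner.

    substrate → open intermediate (k1 = 1.21 × 10⁻⁴ s⁻¹)
    second intermediate → side product (k2 = 2.33 × 10⁻⁵ s⁻¹)
    open intermediate + second intermediate → target (k3 = 1.39 × 10⁻⁵ M⁻¹ s⁻¹)
    partner → second intermediate (k4 = 6.83 × 10⁻⁵ s⁻¹)

| flask | substrate | partner | time |
|---|---|---|---|
| cedar | 2.6 M | 0.700 equiv | 5.0 d |
| alder | 2.6 M | 0.910 equiv | 5.0 d |

1. which of these there is most of at the end, counted by the substrate in it, cedar (open intermediate / substrate / target)
2. which of these there is most of at the end, counted by the substrate in it, alder (open intermediate / substrate / target)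
3. amount of the one of these that there is most of at the end, in percent of the substrate charged, cedar
4. amount of the one of these that there is most of at the end, in percent of the substrate charged, alder

- The partner charge is 1.82 M in cedar and 2.37 M in alder.
- Substrate opens with a half-life of 0.066 d, faster than partner feeds in at 0.12 d. Second intermediate lasts 0.34 d against loss, far less than the 5.0 d run. So you can reckon the end from the fate of each second intermediate.
- That fate is a fork, capture or loss. Define the crossover as the level of open intermediate at which the two run equally, the loss constant over the capture constant: 1.68 M.
- The capture share, the selectivity of the fork, is that level divided by level plus crossover.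
- For the floor, hold the level at the full charge. That gives the most target, so open intermediate ends at no less than 57.4% in cedar and 44.7% in alder.
- For the ceiling, hold the level at that floor. Open intermediate then ends at no more than 67.0% in cedar and 62.8% in alder. This takes the opening as finished early, which the half-lives allow.
- Now replace the falling level by its mean. My reckoning gives 61.1% for cedar and 50.9% for alder. Open intermediate leads in both.
- The forecast says open intermediate at 63% for cedar and open intermediate at 53% for alder, “with capture only modestly favoured and weakening as the open intermediate is used up”. Both values lie inside the brackets, a little above mine.
- The simulation gives open intermediate at 63.3% for cedar and open intermediate at 53.9% for alder.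
- The larger partner charge may be called the main reason alder ends below cedar. Run at cedar's equivalents of partner, alder's open intermediate goes from 53.9% to 63.3%, a gap of 9.4 percentage points. Cedar ends at 1.64 M, close to the crossover, and alder ends below it at 1.40 M.
- A neighbour of cedar holds 1.6 M of substrate at cedar's equivalents and time, so its whole charge sits below the crossover. By the fork, its capture share stays at or under 48.8%, and it ends with 29.5% target against 36.7% in cedar.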